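**Assumption:** the SMILES encodes the (2S)-flavanone (at C2: O1 > aryl > C3 > H, counter-clockwise); 1-bromo-4-(methoxymethoxy)benzene and prenyl-Bpin are treated as catalogue items.

## Retrosynthetic overview
1. Target 14 ⇐ global MOM removal from tris-MOM flavanone 13.
2. 13 ⇐ C2–C1′ disconnection: enantioselective Rh-catalysed 1,4-arylation of chromone 7 with arylboronic acid 12. This dearomatises the γ-pyrone ring and sets C2 directly.
3. 7 ⇐ enaminone annulation of ketone 5 ⇐ symmetric 2,4,6-trihydroxyacetophenone 1 by mono-C-prenylation (symmetry broken) and selective bis-MOM protection. The OH left free sits next to the prenyl group and becomes O1, which places prenyl at C8.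
4. 12 ⇐ directed ortho-metalation/borylation of 10 ⇐ γ-selective (reverse) prenylation of aryl bromide 8.
5. Ring order: rings A and B are bought as aromatics; the pyranone ring is built as an aromatic chromone (step 3) and converted to the chromanone in the key step (step 6).

## Route

**Step 1**
Reactants: 1, 2,4,6-trihydroxyacetophenone
Product: 3, 1-[2,4,6-trihydroxy-3-(3-methylbut-2-en-1-yl)phenyl]ethanone
Conditions: prenyl bromide (1.0 equiv), DBU (1.1 equiv), THF, 0 °C → rt
Reagents that add atoms: 2, prenyl bromide, CC(C)=CCBr
Why: the phloroglucinol-type phenoxide is a soft ambident nucleophile that undergoes direct C-alkylation (SN2) at one of its two equivalent ring CH positions; a modest yield (about 40%) is accepted at the first step, with limiting bromide to suppress di-prenylation.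

**Step 2**
Reactants: 3
Product: 5, 1-[2-hydroxy-4,6-bis(methoxymethoxy)-3-(3-methylbut-2-en-1-yl)phenyl]ethanone
Conditions: MOMCl (2.1 equiv), i-Pr2NEt (3 equiv), CH2Cl2, 0 °C → rt
Reagents that add atoms: 4, chloromethyl methyl ether, COCCl (two equivalents incorporated)
Why: O-alkylation (acetal formation) takes the non-chelated 4-OH and the less hindered 6-OH, while the 2-OH, flanked by prenyl and acetyl and hydrogen-bonded to the carbonyl, stays free; this is the same preference seen in partial O-alkylation of 3-alkylphloroacetophenones.

**Step 3**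
Reactants: 5
Product: 7, 5,7-bis(methoxymethoxy)-8-(3-methylbut-2-en-1-yl)-4H-chromen-4-one
Conditions: DMF-DMA, toluene, 95 °C; then AcOH, 60 °C
Reagents that add atoms: 6, N,N-dimethylformamide dimethyl acetal, COC(OC)N(C)C (supplies C2 of the chromone)
Why: enaminone condensation at the acetyl methyl followed by intramolecular addition–elimination (loss of Me2NH) by the only free phenol gives the chromone; because that phenol is ortho to the prenyl group, the prenyl ends up at C8, and the weak acid leaves the MOM ethers intact.

**Step 4**
Reactants: 8, 1-bromo-4-(methoxymethoxy)benzene; 9, prenylboronic acid pinacol ester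
Product: 10, 1-(methoxymethoxy)-4-(2-methylbut-3-en-2-yl)benzene
Conditions: Pd(OAc)2 (2 mol %), SPhos (4 mol %), aq K3PO4, THF, 40 °C
Reagents that add atoms: none beyond reactant 9 (CC(C)=CCB1OC(C)(C)C(C)(C)O1)
Why: γ-selective Suzuki–Miyaura allyl–aryl coupling, in which SE2′ transmetalation puts Pd on the tertiary carbon and fast reductive elimination gives the branched 1,1-dimethylallyl arene; α/γ selectivity is ligand-controlled, and the ligand given is my best recollection of the γ-selective class and should be confirmed on a test scale.

**Step 5**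
Reactants: 10
Product: 12, [2-(methoxymethoxy)-5-(2-methylbut-3-en-2-yl)phenyl]boronic acid
Conditions: n-BuLi, TMEDA, Et2O, 0 °C; B(Oi-Pr)3, −78 °C → rt; aq NH4Cl
Reagents that add atoms: 11, triisopropyl borate, CC(C)OB(OC(C)C)OC(C)C (boron); water, O (the two B–OH oxygens on hydrolysis)
Why: MOM-directed ortho-lithiation followed by borate quench; the only site ortho to OMOM is the required one, and the side chain has no allylic or benzylic hydrogens to compete.

**Step 6 (key step)**
Reactants: 7; 12 (2.5 equiv)
Product: 13, (2S)-5,7-bis(methoxymethoxy)-2-[2-(methoxymethoxy)-5-(2-methylbut-3-en-2-yl)phenyl]-8-(3-methylbut-2-en-1-yl)-2,3-dihydro-4H-chromen-4-one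
Conditions: [RhCl((S,S)-Ph-bod*)]2 (2.5 mol %), K3PO4 (0.5 equiv), toluene/H2O 10:1, 50 °C
Reagents that add atoms: none (the C3 hydrogen comes from water)
Why: Hayashi–Miyaura Rh-catalysed asymmetric 1,4-addition to the chromone, in which the chiral-diene aryl-Rh species carbometalates C2=C3 on the C2 Re face to give (2S) after protonation of the oxa-π-allyl rhodium. The facial sense is assigned by analogy with the (S)-3-arylcyclohexanones this ligand hand is expected to give, so the (R,R)-diene is used instead if the sense turns out opposite. Rh(I) tolerates the ortho-alkoxy group and both isolated alkenes, and the weak base avoids retro-oxa-Michael opening.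

**Step 7**
Reactants: 13
Product: 14, (2S)-5,7-dihydroxy-2-[2-hydroxy-5-(2-methylbut-3-en-2-yl)phenyl]-8-(3-methylbut-2-en-1-yl)-2,3-dihydro-4H-chromen-4-one (target)
Conditions: 3 M aq HCl/MeOH (1:4), 45–50 °C, 1 h
Reagents that add atoms: none
Why: acid-catalysed acetal hydrolysis removes all three MOM groups under conditions routinely used on prenylated flavanones; it avoids base, which would racemise C2 through the chalcone, and is too mild and brief to hydrate or cyclise the prenyl and 1,1-dimethylallyl groups.

## Compound list
1 | 2,4,6-trihydroxyacetophenone | CC(=O)c1c(O)cc(O)cc1O | starting material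
2 | prenyl bromide | CC(C)=CCBr | starting material
3 | 1-[2,4,6-trihydroxy-3-(3-methylbut-2-en-1-yl)phenyl]ethanone | CC(=O)c1c(O)cc(O)c(CC=C(C)C)c1O | intermediate
4 | chloromethyl methyl ether | COCCl | starting material (reagent)
5 | 1-[2-hydroxy-4,6-bis(methoxymethoxy)-3-(3-methylbut-2-en-1-yl)phenyl]ethanone | CC(=O)c1c(OCOC)cc(OCOC)c(CC=C(C)C)c1O | intermediate
6 | N,N-dimethylformamide dimethyl acetal | COC(OC)N(C)C | starting material (reagent)
7 | 5,7-bis(methoxymethoxy)-8-(3-methylbut-2-en-1-yl)-4H-chromen-4-one | O=c1ccoc2c(CC=C(C)C)c(OCOC)cc(OCOC)c12 | intermediate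
8 | 1-bromo-4-(methoxymethoxy)benzene | COCOc1ccc(Br)cc1 | starting material
9 | 4,4,5,5-tetramethyl-2-(3-methylbut-2-en-1-yl)-1,3,2-dioxaborolane | CC(C)=CCB1OC(C)(C)C(C)(C)O1 | starting material
10 | 1-(methoxymethoxy)-4-(2-methylbut-3-en-2-yl)benzene | C=CC(C)(C)c1ccc(OCOC)cc1 | intermediate
11 | triisopropyl borate | CC(C)OB(OC(C)C)OC(C)C | starting material (reagent)
12 | [2-(methoxymethoxy)-5-(2-methylbut-3-en-2-yl)phenyl]boronic acid | C=CC(C)(C)c1ccc(OCOC)c(B(O)O)c1 | intermediate
13 | (2S)-5,7-bis(methoxymethoxy)-2-[2-(methoxymethoxy)-5-(2-methylbut-3-en-2-yl)phenyl]-8-(3-methylbut-2-en-1-yl)chroman-4-one | C=CC(C)(C)c1ccc(OCOC)c([C@@H]2CC(=O)c3c(OCOC)cc(OCOC)c(CC=C(C)C)c3O2)c1 | intermediate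
14 | (2S)-5,7-dihydroxy-2-[2-hydroxy-5-(2-methylbut-3-en-2-yl)phenyl]-8-(3-methylbut-2-en-1-yl)chroman-4-one | C=CC(C)(C)c1ccc(O)c([C@@H]2CC(=O)c3c(O)cc(O)c(CC=C(C)C)c3O2)c1 | target

## Summary
Total steps: 7. Longest linear sequence: 5 (steps 1 → 2 → 3 → 6 → 7); the side branch is steps 4 → 5.

Three steps most likely to fail:
1. **Step 6** (ortho-substituted boronic acid adding to an electron-rich 5,7-dialkoxychromone; protodeboronation, low conversion or low ee). Fallback: abandon the C2–aryl disconnection. Quench the aryllithium from 10 with DMF to get the aldehyde, condense it with ketone 5 (Claisen–Schmidt) to the 2′-hydroxychalcone, and close the ring by a bifunctional cinchona-thiourea-catalysed asymmetric oxa-Michael reaction.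
2. **Step 2** (MOM protection may not fully discriminate the two chelatable ortho-OH groups, which would carry through to a 6-prenyl isomer). Fallback: install the prenyl group by rearrangement instead. Take 5,7-dihydroxychromone to its 7-O-MOM, 5-O-prenyl ether and run a Eu(fod)3-catalysed Claisen–Cope shift (O5 → C6 → C8), which delivers the prenyl group to C8 only.
3. **Step 7** (acid could erode ee through ring-opening assisted by the 2′-OH, or cyclise the 8-prenyl group onto the 7-OH). Fallback: change the protecting-group plan. Use TBS ethers on ring A and carry the B-ring partner as the free 2-hydroxyarylboronic acid, so the final step is a buffered fluoride desilylation (HF·pyridine or TBAF/AcOH) with no acid.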